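- The easy step comes first: one electrophile meets one nucleophile and gives target, and by itself that step makes no homo dimer.

| setting | birch | maple | west | south-east | east |
|---|---|---|---|---|---|
| electrophile | 0.050 M | 0.050 M | 0.050 M (fed, over 30 h) | 0.050 M | 0.050 M |
| nucleophile | 1.2 equiv | 1.2 equiv | 1.20 equiv | 1.20 equiv (fed, over 30 h) | 1.20 equiv |
| free base | 0.50 equiv | 1 equiv | 0.500 equiv | 0.500 equiv | 0.500 equiv |
| remark | run made earlier | run made earlier | all else is in the flask from the start; the feed brings no volume worth counting | all else is in the flask from the start; the feed brings no volume worth counting | everything together at the start |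
| time |  |  | 40 h | 40 h | 40 h |

| run | time / h | homo dimer / % | target / % |
|---|---|---|---|
| birch | 3.00 | 3.5 | 8.0 |
| birch | 6.00 | 7.7 | 13.2 |
| birch | 10.0 | 10.8 | 18.6 |
| birch | 15.0 | 13.8 | 23.2 |
| birch | 20.0 | 15.8 | 26.7 |
| birch | 25.0 | 16.5 | 28.6 |
| maple | 1.00 | 1.9 | 3.5 |
| maple | 1.33 | 2.5 | 3.8 |
| maple | 2.00 | 3.6 | 6.0 |
| maple | 3.00 | 4.4 | 8.0 |
| maple | 5.00 | 6.0 | 11.8 |
| maple | 8.00 | 9.1 | 16.9 |
| maple | 12.0 | 11.6 | 21.3 |

(each reading ± 0.3 percentage points)

* the flask with the highest amount of homo dimer, in percent of the electrophile charged ("all alike" if they lie within 1.5 percentage points) (west / south-east / east / all alike)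
* final homo dimer, as a percentage of the electrophile charged, in west
* final homo dimer, as a percentage of the electrophile charged, in south-east
* final homo dimer, as a percentage of the electrophile charged, in east

- percentages count the electrophile that a species holds: one homo dimer counts as two

- One more step: two electrophile give homo dimer. In birch the dimer slope falls to 0.390 of its early value, and the square of the fall in the most electrophile the readings allow, 0.507, lies nearer than its plain fall, 0.712.
- So electrophile concentration sets the order: homo dimer over target, as rates, equals a selectivity factor times electrophile over nucleophile. The factor, read as the pooled dimer-to-target ratio at 3.00 h times the nucleophile equivalents, is 0.593. First order in nucleophile is assumed, since every run held 1.2 equiv.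
- The same readings give a dimer constant of 0.0149 h⁻¹. With no target step, south-east would reach 37.3 %.
- Adding the nucleophile feed, the two rates cross near 14.8 h, with 18.1 % dimer and about 11.0 % target formed. East, extended from birch, reaches 19.2 %. Scaling its late gain by the squared electrophile ratio gives south-east 24.9 %.
- West is reckoned with the nucleophile held at its charge, a simplification, as the target step uses nucleophile up; this gives the electrophile a single loss constant of 0.0302 h⁻¹. On that constant the reckoning puts electrophile at 65.8 % by the end of the feed and homo dimer at 11.2 %.
- The rest: free base enters this reckoning nowhere, and target reads 8.0 % in birch and 8.0 % in maple at 3.00 h.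
- The forecast names south-east, with 10 % in west, 19.5 % in east and 21 % in south-east (17 % to 32 %), lower than this reckoning, on the ground “Early starvation could favour dimer”.
- The flasks give 12.3 % in west, 29.1 % in south-east and 20.0 % in east, so south-east stands highest, and south-east exceeds the reckoning.

    acid set free + free base ⇌ salt of the base (K = 320 L mol⁻¹, k = 0.0470 L mol⁻¹ min⁻¹)
    nucleophile + acid set free ⇌ protonated nucleophile, settled at all times (K = 350 L mol⁻¹)
    2 electrophile → homo dimer (k = 0.00260 L mol⁻¹ min⁻¹)
    electrophile + nucleophile → acid set free + target (k = 0.00870 L mol⁻¹ min⁻¹)
    electrophile + target → side product (k = 0.00750 L mol⁻¹ min⁻¹)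

- In south-east at 30.0 h, the factor gives a rate ratio of 0.362, far below the standing homo dimer over target, 1.39. In west at 40.0 h the factor gives 0.493 against a standing 0.426. Its neighbour at 0.013 M electrophile, with 77 % of electrophile and 77 % of nucleophile left, gives 0.497 against a standing 0.409, with homo dimer at 5.97 %.

(The data were generated by integration with made-up constants, and the scatter is random.)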